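## Retrosynthetic overview

1. C-3 (S) is set last: Pd/PHOX enantioselective protonation of the achiral per-Alloc enol carbonate 19 of the racemic isoflavanone, with all four Alloc groups removed in the same operation.
2. A and C rings form in one operation from pyrone 12: Mg-templated Claisen aromatisation (A ring), then loss of MeOH and oxa-Michael closure (C ring).
3. C4–CH2 bond: triacetic acid lactone dianion + α-aryl-β-methoxy ester 9.
4. C3–C1′ bond: arylzinc + methyl 2-bromo-3-methoxypropanoate (Ni). The B ring comes from 3-methoxyphenol by two directed metalations, geranyl first, between the two oxygens.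
5. Ring order: B (bought) → A → C, the last two together in step 5.

The PHOX ligand with Meldrum's acid is to give the (3S) ketone, the face being chosen by the ligand enantiomer; the sense must be checked on the first run (chiral HPLC/ECD).

"Geranyl" = (2E)-3,7-dimethylocta-2,6-dien-1-yl throughout.

## Route

Step 1
Reactants: 1 3-methoxyphenol
Product: 2 1-methoxy-3-(methoxymethoxy)benzene
Conditions: NaH, MOMCl, THF, 0 °C → rt
Reagents that add atoms: chloromethyl methyl ether (MOMCl), COCCl
Why: Williamson-type O-alkylation of the sodium phenoxide installs the MOM acetal that later directs both ortho-metalations; no stereocentre is involved.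

Step 2
Reactants: 2 1-methoxy-3-(methoxymethoxy)benzene; 3 geranyl bromide
Product: 5 2-geranyl-1-methoxy-3-(methoxymethoxy)benzene, via 2-lithio arene 4 (not isolated)
Conditions: n-BuLi, THF, 0 °C → rt; CuBr·SMe2 (0.5 equiv), −40 °C; 3, → rt
Reagents that add atoms: none
Why: Directed ortho-metalation takes place at C-2, flanked by OMe and OMOM, and the arylcopper species is allylated at the primary carbon of geranyl bromide (SN2, E-olefin retained).

Step 3
Reactants: 5 2-geranyl-1-methoxy-3-(methoxymethoxy)benzene; 6 methyl 2-bromo-3-methoxypropanoate (racemic)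
Product: 9 methyl 2-[3-geranyl-4-methoxy-2-(methoxymethoxy)phenyl]-3-methoxypropanoate (racemic), via aryllithium 7 (not isolated), via arylzinc chloride 8 (not isolated)
Conditions: s-BuLi, TMEDA, THF, −78 °C; ZnCl2, −78 → 0 °C; then 6, NiCl2·glyme (10 mol%), dtbbpy (12 mol%), THF/DMA, 0 °C → rt
Reagents that add atoms: none
Why: A second directed ortho-metalation, ortho to the stronger OMOM director and run cold to avoid deprotonating the allylic-benzylic CH2, is followed by Li→Zn exchange and Ni-catalysed Negishi coupling with the secondary α-bromo ester; the new stereocentre is left racemic because it is erased and reset later.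

Step 4
Reactants: 9 methyl 2-[3-geranyl-4-methoxy-2-(methoxymethoxy)phenyl]-3-methoxypropanoate; 10 4-hydroxy-6-methyl-2H-pyran-2-one (triacetic acid lactone)
Product: 12 6-{3-[3-geranyl-4-methoxy-2-(methoxymethoxy)phenyl]-4-methoxy-2-oxobutyl}-4-hydroxy-2H-pyran-2-one (racemic), via dilithiated pyrone 11 (not isolated)
Conditions: 10 (3 equiv), LDA (6.2 equiv), THF, −78 → −20 °C; then 9, −78 → 0 °C; 1 M HCl
Reagents that add atoms: none
Why: Claisen-type C-acylation at the 6-CH2 terminus of the pyrone dianion (polyketide chain extension), with excess dianion to absorb the acidic product and any ester enolisation; the β-OMe is too poor a leaving group to be lost from the ester enolate in the cold.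

Step 5 (key step)
Reactants: 12 6-{3-[3-geranyl-4-methoxy-2-(methoxymethoxy)phenyl]-4-methoxy-2-oxobutyl}-4-hydroxy-2H-pyran-2-one
Product: 17 rac-3-(3-geranyl-2-hydroxy-4-methoxyphenyl)-5,7-dihydroxychroman-4-one, via triketo ester 13 (not isolated), via acylphloroglucinol 14 (not isolated), via aryl vinyl ketone 15 (not isolated), via MOM-protected isoflavanone 16 (not isolated)
Conditions: Mg(OMe)2 (8 equiv), MeOH, reflux, Ar, 16 h; then 3 M HCl/MeOH, 40 °C, 2 h
Reagents that add atoms: none
Why: Proposed new method: Mg(OMe)2 opens the pyrone to the Mg-chelated methyl 3,5,7-trioxo ester 13, whose C-6 carbanion closes onto the ester (biomimetic Claisen cyclisation/aromatisation, A ring, 14), E1cB loss of methanol then gives enone 15, 6-endo oxa-Michael addition of an ortho phenoxide closes the C ring (16) and the acidic work-up cleaves the MOM ether; the closest known reactions are the Mg(OMe)2 conversion of 6-(2-oxoalkyl)-4-hydroxy-2-pyrones into acylphloroglucinols and the mild-base closure of 2-hydroxy-α-(alkoxymethyl)deoxybenzoins to isoflavanones; C-3 is formed racemic by uncontrolled protonation.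

Step 6
Reactants: 17 rac-3-(3-geranyl-2-hydroxy-4-methoxyphenyl)-5,7-dihydroxychroman-4-one
Product: 19 allyl 3-[2-(allyloxycarbonyloxy)-3-geranyl-4-methoxyphenyl]-5,7-bis(allyloxycarbonyloxy)-2H-chromen-4-yl carbonate, via tris(allyl carbonate) 18 (not isolated)
Conditions: AllocCl (3.3 equiv), Et3N, DMAP (cat.), THF, 0 °C → rt; then −78 °C, KHMDS (1.1 equiv), AllocCl (1.2 equiv)
Reagents that add atoms: allyl chloroformate (AllocCl), C=CCOC(Cl)=O
Why: Phenol O-acylation followed by O-acylation of the potassium enolate with the chloroformate gives the allyl enol carbonate, which makes C-3 sp2 (stereocentre erased) and puts a Pd-labile allyl carbonate on every oxygen.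

Step 7
Reactants: 19 allyl 3-[2-(allyloxycarbonyloxy)-3-geranyl-4-methoxyphenyl]-5,7-bis(allyloxycarbonyloxy)-2H-chromen-4-yl carbonate
Product: 20 (3S)-3-(3-geranyl-2-hydroxy-4-methoxyphenyl)-5,7-dihydroxychroman-4-one
Conditions: Pd2(dba)3 (5 mol%), (CF3)3-t-BuPHOX (12.5 mol%, its enantiomer chosen for the 3S configuration), Meldrum's acid (6 equiv), THF, rt → 40 °C
Reagents that add atoms: none
Why: Proposed new method: Pd(0)/PHOX ionises all four allyl carbonates, CO2 is lost, Meldrum's acid traps the allyl groups and protonates the phenoxides, and the chiral Pd–PHOX enolate is protonated at C-3 on one face to give the (S)-ketone; the closest known reaction is the Pd-catalysed decarboxylative asymmetric protonation of isoflavanone allyl β-keto esters with Meldrum's acid, where ortho-substituted 3-aryl groups give the highest ee, and the new elements are the enol-carbonate entry and the simultaneous Alloc removal from three phenols.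

## Compound list

1 | 3-methoxyphenol | COc1cccc(O)c1 | starting material
2 | 1-methoxy-3-(methoxymethoxy)benzene | COc1cccc(OCOC)c1 | intermediate
3 | geranyl bromide, (2E)-1-bromo-3,7-dimethylocta-2,6-diene | BrC/C=C(\C)CCC=C(C)C | starting material
4 | 2-lithio-1-methoxy-3-(methoxymethoxy)benzene (not isolated) | COc1cccc(OCOC)c1[Li] | intermediate
5 | 2-geranyl-1-methoxy-3-(methoxymethoxy)benzene | COc1cccc(OCOC)c1C/C=C(\C)CCC=C(C)C | intermediate
6 | methyl 2-bromo-3-methoxypropanoate (racemic) | COCC(Br)C(=O)OC | starting material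
7 | [3-geranyl-4-methoxy-2-(methoxymethoxy)phenyl]lithium (not isolated) | COc1ccc([Li])c(OCOC)c1C/C=C(\C)CCC=C(C)C | intermediate
8 | [3-geranyl-4-methoxy-2-(methoxymethoxy)phenyl]zinc chloride (not isolated) | COc1ccc([Zn]Cl)c(OCOC)c1C/C=C(\C)CCC=C(C)C | intermediate
9 | methyl 2-[3-geranyl-4-methoxy-2-(methoxymethoxy)phenyl]-3-methoxypropanoate (racemic) | COCC(C(=O)OC)c1ccc(OC)c(C/C=C(\C)CCC=C(C)C)c1OCOC | intermediate
10 | 4-hydroxy-6-methyl-2H-pyran-2-one (triacetic acid lactone) | Cc1cc(O)cc(=O)o1 | starting material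
11 | dilithio dianion of 10 at O-4 and 6-CH2 (not isolated) | [Li]Cc1cc(O[Li])cc(=O)o1 | intermediate
12 | 6-{3-[3-geranyl-4-methoxy-2-(methoxymethoxy)phenyl]-4-methoxy-2-oxobutyl}-4-hydroxy-2H-pyran-2-one (racemic) | COCC(C(=O)Cc1cc(O)cc(=O)o1)c1ccc(OC)c(C/C=C(\C)CCC=C(C)C)c1OCOC | intermediate
13 | methyl 8-[3-geranyl-4-methoxy-2-(methoxymethoxy)phenyl]-9-methoxy-3,5,7-trioxononanoate (racemic, Mg chelate in the flask, not isolated) | COCC(C(=O)CC(=O)CC(=O)CC(=O)OC)c1ccc(OC)c(C/C=C(\C)CCC=C(C)C)c1OCOC | intermediate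
14 | 2-[3-geranyl-4-methoxy-2-(methoxymethoxy)phenyl]-3-methoxy-1-(2,4,6-trihydroxyphenyl)propan-1-one (racemic, not isolated) | COCC(C(=O)c1c(O)cc(O)cc1O)c1ccc(OC)c(C/C=C(\C)CCC=C(C)C)c1OCOC | intermediate
15 | 2-[3-geranyl-4-methoxy-2-(methoxymethoxy)phenyl]-1-(2,4,6-trihydroxyphenyl)prop-2-en-1-one (not isolated) | C=C(C(=O)c1c(O)cc(O)cc1O)c1ccc(OC)c(C/C=C(\C)CCC=C(C)C)c1OCOC | intermediate
16 | rac-3-[3-geranyl-4-methoxy-2-(methoxymethoxy)phenyl]-5,7-dihydroxychroman-4-one (not isolated) | COCOc1c(C2COc3cc(O)cc(O)c3C2=O)ccc(OC)c1C/C=C(\C)CCC=C(C)C | intermediate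
17 | rac-3-(3-geranyl-2-hydroxy-4-methoxyphenyl)-5,7-dihydroxychroman-4-one | COc1ccc(C2COc3cc(O)cc(O)c3C2=O)c(O)c1C/C=C(\C)CCC=C(C)C | intermediate
18 | rac-5,7,2′-tris(allyl carbonate) of 17 (not isolated) | COc1ccc(C2COc3cc(OC(=O)OCC=C)cc(OC(=O)OCC=C)c3C2=O)c(OC(=O)OCC=C)c1C/C=C(\C)CCC=C(C)C | intermediate
19 | allyl 3-[2-(allyloxycarbonyloxy)-3-geranyl-4-methoxyphenyl]-5,7-bis(allyloxycarbonyloxy)-2H-chromen-4-yl carbonate (achiral) | COc1ccc(C2=C(OC(=O)OCC=C)c3c(OC(=O)OCC=C)cc(OC(=O)OCC=C)cc3OC2)c(OC(=O)OCC=C)c1C/C=C(\C)CCC=C(C)C | intermediate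
20 | (3S)-3-(3-geranyl-2-hydroxy-4-methoxyphenyl)-5,7-dihydroxychroman-4-one | COc1ccc([C@H]2COc3cc(O)cc(O)c3C2=O)c(O)c1C/C=C(\C)CCC=C(C)C | target

## Step count

Total steps: 7. Longest linear sequence: 7 (from 3-methoxyphenol).

## Three steps most likely to fail

Step 5 (key double ring formation). The risks are aldol-type closure of 13 to a resorcylate instead of the Claisen mode, and slow loss of methanol from the Mg-chelated ketone 14. The fallback sets out from 9 and returns at 17, taking the A ring from phloroglucinol. Ester 9 is converted (MeNHOMe·HCl, i-PrMgCl) into the Weinreb amide 2-[3-geranyl-4-methoxy-2-(methoxymethoxy)phenyl]-N,3-dimethoxy-N-methylpropanamide F1. Commercial phloroglucinol is protected as 1,3,5-tris(methoxymethoxy)benzene F2 and lithiated with n-BuLi to 2,4,6-tris(methoxymethoxy)phenyllithium F3. F3 is acylated by F1 to the tetra-MOM aryl ketone F4. HCl/MeOH then gives the tetrahydroxy β-methoxy ketone F5, and K2CO3 in refluxing acetone (E1cB, then oxa-Michael) closes it to 17.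

Step 7 (enantioselective protonation). The risks are erosion of ee by the phenols released in the same flask and competing C-allylation; the product may also need an ee upgrade by crystallisation. The fallback sets out from 17 and returns at 20, replacing protonation by a reduction/oxidation sequence. 17 is protected (MOMCl, i-Pr2NEt, DMAP) as the racemic tris-MOM isoflavanone F6. Asymmetric transfer hydrogenation with dynamic kinetic resolution (RuCl[(S,S)-TsDPEN](p-cymene), HCO2H/Et3N) gives the cis-(3S,4S)-isoflavan-4-ol F7. Buffered Dess–Martin oxidation gives the (S)-tris-MOM isoflavanone F8, and HCl/MeOH at 0 °C → rt releases 20.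

Step 4 (dianion acylation). The risk is that the basic dianion enolises the α-aryl ester instead of acylating. The fallback sets out from 9 and returns at 12, replacing the Claisen acylation by aldehyde addition and oxidation. 9 is reduced with DIBAL-H at −78 °C to the aldehyde 2-[3-geranyl-4-methoxy-2-(methoxymethoxy)phenyl]-3-methoxypropanal F9. Dianion 11 adds to F9 (1,2-addition outruns proton transfer) to give the hydroxy pyrone F10, and Dess–Martin oxidation gives 12.

## Further compounds

F1 | step 5 | 2-[3-geranyl-4-methoxy-2-(methoxymethoxy)phenyl]-N,3-dimethoxy-N-methylpropanamide (racemic) | COCC(C(=O)N(C)OC)c1ccc(OC)c(C/C=C(\C)CCC=C(C)C)c1OCOC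
F2 | step 5 | 1,3,5-tris(methoxymethoxy)benzene | COCOc1cc(OCOC)cc(OCOC)c1
F3 | step 5 | 2,4,6-tris(methoxymethoxy)phenyllithium | [Li]c1c(OCOC)cc(OCOC)cc1OCOC
F4 | step 5 | 2-[3-geranyl-4-methoxy-2-(methoxymethoxy)phenyl]-3-methoxy-1-[2,4,6-tris(methoxymethoxy)phenyl]propan-1-one (racemic) | COCC(C(=O)c1c(OCOC)cc(OCOC)cc1OCOC)c1ccc(OC)c(C/C=C(\C)CCC=C(C)C)c1OCOC
F5 | step 5 | 2-(3-geranyl-2-hydroxy-4-methoxyphenyl)-3-methoxy-1-(2,4,6-trihydroxyphenyl)propan-1-one (racemic) | COCC(C(=O)c1c(O)cc(O)cc1O)c1ccc(OC)c(C/C=C(\C)CCC=C(C)C)c1O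
F6 | step 7 | rac-3-[3-geranyl-4-methoxy-2-(methoxymethoxy)phenyl]-5,7-bis(methoxymethoxy)chroman-4-one | COc1ccc(C2COc3cc(OCOC)cc(OCOC)c3C2=O)c(OCOC)c1C/C=C(\C)CCC=C(C)C
F7 | step 7 | (3S,4S)-3-[3-geranyl-4-methoxy-2-(methoxymethoxy)phenyl]-5,7-bis(methoxymethoxy)chroman-4-ol (cis) | COc1ccc([C@H]2COc3cc(OCOC)cc(OCOC)c3[C@H]2O)c(OCOC)c1C/C=C(\C)CCC=C(C)C
F8 | step 7 | (3S)-3-[3-geranyl-4-methoxy-2-(methoxymethoxy)phenyl]-5,7-bis(methoxymethoxy)chroman-4-one | COc1ccc([C@H]2COc3cc(OCOC)cc(OCOC)c3C2=O)c(OCOC)c1C/C=C(\C)CCC=C(C)C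
F9 | step 4 | 2-[3-geranyl-4-methoxy-2-(methoxymethoxy)phenyl]-3-methoxypropanal (racemic) | COCC(C=O)c1ccc(OC)c(C/C=C(\C)CCC=C(C)C)c1OCOC
F10 | step 4 | 6-{3-[3-geranyl-4-methoxy-2-(methoxymethoxy)phenyl]-2-hydroxy-4-methoxybutyl}-4-hydroxy-2H-pyran-2-one (diastereomer mixture) | COCC(C(O)Cc1cc(O)cc(=O)o1)c1ccc(OC)c(C/C=C(\C)CCC=C(C)C)c1OCOC
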